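Ring A is disconnected at C2–C3 and C4–C18 (labdane numbering), which leaves ring B to be supplied intact by (R)-carvone, whose stereocentre becomes C5. One mixed Kolbe electrolysis of a C10 propanoic acid with acetic acid then closes ring A by 6-endo attack of the C2 radical on a C5-bound acrylate and caps the C4 radical with methyl. The step exploits the α-ester radical at C4 of ring A: the axial C10 methyl screens its β-face, so methyl enters from the α-face and gives equatorial C18 and the axial C19 ester. The precursor is a carvone-derived cyclohexenone carrying trans acrylate (C5) and propanoic acid (C10) arms; the C11–C16 chain follows through a C9 enol triflate.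

Key step: step 8

Assumption: ring atoms carry labdane numbers throughout (carvone C1, C2, C3, C4, C5, C6 become C9, C8, C7, C6, C5, C10), and the silyl ether 19 of but-3-yn-1-ol is taken as purchased.

Step 1
Reactants: 1 (R)-carvone
Product: 3 6-methylcarvone (mixture of C6 epimers), via lithium dienolate 2 (not isolated)
Conditions: LiN(i-Pr)2, THF, −78 °C; then MeI, −78 → 0 °C
Reagents that add atoms: iodomethane, CI
Why: Kinetic deprotonation at the α′-carbon (the future C10) and SN2 methylation of the cross-conjugated lithium dienolate is a routine enolate alkylation of carvone; the new centre is left uncontrolled because step 2 planarises it again.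

Step 2
Reactants: 3 6-methylcarvone; 4 allyl bromide
Product: 6 6-allyl-6-methylcarvone (allyl trans to isopropenyl), via lithium dienolate 5 (not isolated)
Conditions: LiN(i-Pr)2, THF, −78 → 0 °C; then 4, DMPU, −78 °C → rt
Reagents that add atoms: none
Why: Enolate alkylation of the tetrasubstituted α′-dienolate, in which allyl bromide is taken up on the face anti to the C5 isopropenyl group and so sets the quaternary C10 with methyl cis and the three-carbon arm trans to the C5 substituent; an allyl group is used as the propanoic acid precursor because Michael addition of such dienolates to acrylates runs on to bicyclo[2.2.2]octanones.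

Step 3
Reactants: 6 6-allyl-6-methylcarvone
Product: 8 6-(3-hydroxypropyl)-2,6-dimethyl-5-(prop-1-en-2-yl)cyclohex-2-en-1-one, via B-alkyldicyclohexylborane 7 (not isolated)
Conditions: Cy2BH (BH3·SMe2, cyclohexene), THF, 0 °C; then 30% H2O2, pH 7 phosphate buffer, MeOH, 0 °C → rt
Reagents that add atoms: hydrogen peroxide, OO
Why: Hydroboration–oxidation with a bulky dialkylborane, which adds anti-Markovnikov to the monosubstituted allyl alkene much faster than to the hindered 1,1-disubstituted isopropenyl group or to the conjugated ketone flanked by C10 and the C8 methyl, while neutral buffered peroxide cleaves the C–B bond without nucleophilic epoxidation of the enone; no stereocentre is formed.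

Step 4
Reactants: 8 hydroxypropyl enone
Product: 10 2-[2-(3-hydroxypropyl)-2,4-dimethyl-3-oxocyclohex-4-en-1-yl]prop-2-enal, via allylic alcohol 9 (not isolated)
Conditions: SeO2 (0.3 equiv), t-BuOOH, CH2Cl2, rt; then MnO2, CH2Cl2, rt
Reagents that add atoms: tert-butyl hydroperoxide, CC(C)(C)OO; selenium dioxide (catalytic oxygen relay), O=[Se]=O
Why: Catalytic selenium dioxide allylic oxidation (ene reaction, then [2,3]-sigmatropic shift) takes place at the methyl group of the only electron-rich 1,1-disubstituted alkene, and MnO2 then oxidises the allylic alcohol alone, so that alcohol and any enal already present converge while the saturated primary alcohol survives; no stereocentre is formed.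

Step 5
Reactants: 10 enal
Product: 11 2-[2-(3-hydroxypropyl)-2,4-dimethyl-3-oxocyclohex-4-en-1-yl]prop-2-enoic acid
Conditions: NaClO2, NaH2PO4, 2-methylbut-2-ene, t-BuOH/H2O, 0 °C → rt
Reagents that add atoms: sodium chlorite, [Na+].[O-]Cl=O
Why: Pinnick oxidation converts the 2-substituted acrolein into the acrylic acid with chlorite, and 2-methylbut-2-ene scavenges the hypochlorous acid so that the alkenes and the primary alcohol are spared.

Step 6
Reactants: 11 acrylic acid
Product: 12 methyl 2-[2-(3-hydroxypropyl)-2,4-dimethyl-3-oxocyclohex-4-en-1-yl]prop-2-enoate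
Conditions: MeI, KHCO3, DMF, rt
Reagents that add atoms: iodomethane, CI
Why: SN2 O-alkylation of the carboxylate with iodomethane under bicarbonate, a base too weak to deprotonate the alcohol or to start conjugate additions to the acrylate or the enone.

Step 7
Reactants: 12 hydroxy acrylate
Product: 14 seco-acid 3-[6-(3-methoxy-3-oxoprop-1-en-2-yl)-1,3-dimethyl-2-oxocyclohex-3-en-1-yl]propanoic acid, via aldehyde 13 (not isolated)
Conditions: TEMPO (cat.), PhI(OAc)2, MeCN/H2O, rt
Reagents that add atoms: water, O
Why: Nitroxyl-catalysed oxidation of the primary alcohol through aldehyde 13 and its hydrate to the carboxylic acid in aqueous acetonitrile, conditions that leave the acrylate, the enone and the methyl ester untouched.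

Step 8
Reactants: 14 seco-acid; 15 acetic acid (20 equiv)
Product: 16 methyl 9-oxo-11,12,13,14,15,16-hexanorlabd-7-en-19-oate
Conditions: Pt anode, Pt cathode, undivided cell, KOH (5 mol % of total acid), MeOH, ca. 0.2 A cm−2, 15–20 °C
Reagents that add atoms: none
Why: Proposed new method: anodic oxidation of the carboxylate of 14 at platinum and loss of CO2 give the primary C2 radical, which adds to the unsubstituted CH2 terminus (C3) of the acrylate, and the tertiary α-ester radical that results at C4 combines with a methyl radical made at the same anode from the large excess of acetate. The closest known reaction type is the mixed Kolbe electrolysis of unsaturated acids in which a 5-exo cyclisation precedes coupling with the radical of the co-acid; new here are the 6-endo mode and the capture at a tertiary centre. Ring A closes 6-endo-trig, because the 5-exo alternative would have to attack the fully substituted, ester-bearing C4 and would lose the polarity match between a nucleophilic alkyl radical and the acrylate β-carbon. The ring fusion is fixed trans by the trans arms already on C5 and C10, and the one new stereocentre, C4, is controlled by the axial C10 methyl, which screens the β-face so that methyl bonds from the α-face (equatorial C18, axial C19 ester). The step needs cyclisation at the acrylate in preference to the enone carbon C7 and cross- in preference to homo-coupling: the diequatorial conformer holds C2 next to C3 whereas C7 is a hindered, trisubstituted acceptor reachable only from the diaxial conformer, and the excess of acetic acid makes methyl the dominant partner of the C4 radical. Neither the primary C2 radical nor the electron-poor C4 radical is readily oxidised further at the anode, so cation-derived (Hofer–Moest) products should stay minor.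

Step 9
Reactants: 16 keto ester
Product: 18 methyl 9-(trifluoromethylsulfonyloxy)-11,12,13,14,15,16-hexanorlabd-8-en-19-oate, via lithium enolate 17 (not isolated)
Conditions: LiBH(sec-Bu)3, THF, −78 °C; then PhNTf2, −78 °C → rt
Reagents that add atoms: N-phenylbis(trifluoromethanesulfonimide), O=S(=O)(N(c1ccccc1)S(=O)(=O)C(F)(F)F)C(F)(F)F
Why: Conjugate reduction of the enone by the bulky borohydride, whose 1,2-attack is blocked by the quaternary C10, gives the C8=C9 enolate regiospecifically, and O-sulfonylation with PhNTf2 gives the enol triflate; C8 stays sp2, so no stereocentre is formed, and the hindered C19 ester is inert at −78 °C.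

Step 10
Reactants: 19 tert-butyl(but-3-yn-1-yloxy)dimethylsilane
Product: 21 (E)-5-(tert-butyldimethylsilyloxy)-3-methylpent-2-en-1-ol, via alkenylalane 20 (not isolated)
Conditions: Me3Al, Cp2ZrCl2 (0.25 equiv), CH2Cl2, 0 °C → rt; then (CH2O)n, THF, 0 °C → rt; aq. potassium sodium tartrate
Reagents that add atoms: trimethylaluminium, C[Al](C)C; paraformaldehyde (as formaldehyde), C=O
Why: Negishi zirconium-catalysed carboalumination adds methyl and aluminium syn across the terminal alkyne with methyl on the internal carbon, and the alkenylalane adds to formaldehyde with retention of alkene geometry, which fixes the E-trisubstituted C13=C14 alkene.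

Step 11
Reactants: 21 allylic alcohol
Product: 22 (E)-1-(tert-butyldiphenylsilyloxy)-5-(tert-butyldimethylsilyloxy)-3-methylpent-2-ene
Conditions: t-BuPh2SiCl, imidazole, CH2Cl2, rt
Reagents that add atoms: tert-butyl(chloro)diphenylsilane, CC(C)(C)[Si](Cl)(c1ccccc1)c1ccccc1
Why: Imidazole-promoted silylation of the primary allylic alcohol installs a silyl ether that is more robust than the one on the homoallylic oxygen and survives steps 12 to 14.

Step 12
Reactants: 22 bis-silyl ether
Product: 23 (E)-5-(tert-butyldiphenylsilyloxy)-3-methylpent-3-en-1-ol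
Conditions: camphorsulfonic acid (cat.), MeOH/CH2Cl2, 0 °C
Reagents that add atoms: none
Why: Acid-catalysed methanolysis (selective desilylation) removes the small tert-butyldimethylsilyl group much faster than the bulkier tert-butyldiphenylsilyl group, so only the homoallylic alcohol is released.

Step 13
Reactants: 23 homoallylic alcohol
Product: 24 (E)-tert-butyl[(5-iodo-3-methylpent-2-en-1-yl)oxy]diphenylsilane
Conditions: I2, PPh3, imidazole, CH2Cl2, 0 °C → rt
Reagents that add atoms: iodine, II
Why: Appel-type iodination: the alcohol is activated as an alkoxyphosphonium ion and displaced by iodide in an SN2 step, with the silyl ether and the alkene unaffected.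

Step 14
Reactants: 18 enol triflate; 24 iodide
Product: 26 methyl 15-(tert-butyldiphenylsilyloxy)labda-8,13E-dien-19-oate, via alkylzinc iodide 25 (not isolated)
Conditions: 24, Zn dust (activated with BrCH2CH2Br, Me3SiCl), LiCl, THF, 40 °C; then 18, PdCl2(dppf) (5 mol %), THF/NMP, 60 °C
Reagents that add atoms: none
Why: Negishi sp3–sp2 cross-coupling: zinc inserts into the primary C–I bond, the alkylzinc transmetalates to the alkenylpalladium formed from the enol triflate, and the wide-bite-angle dppf ligand favours reductive elimination over β-hydride loss; the C8=C9 position and the E-alkene are carried over unchanged and the ester does not react with the zinc reagent.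

Step 15
Reactants: 26 silyl ether ester
Product: 28 15-hydroxylabda-8,13E-dien-19-oic acid, via lithium carboxylate 27 (not isolated)
Conditions: n-PrSLi (n-PrSH, n-BuLi), HMPA, rt; then Bu4NF, THF, rt; aq. NH4Cl, HCl to pH 3
Reagents that add atoms: none
Why: Thiolate SN2 dealkylation at the ester methyl, which does not require access to the shielded axial carbonyl, is followed in the same flask by fluoride cleavage of the silyl ether; no stereocentre or alkene is affected.

Step 16
Reactants: 28 hydroxy acid
Product: 30 15-acetoxylabda-8,13E-dien-19-oic acid (target), via mixed anhydride 29 (not isolated)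
Conditions: Ac2O, pyridine, DMAP (cat.), CH2Cl2, 0 °C → rt; then H2O, THF, rt
Reagents that add atoms: acetic anhydride, CC(=O)OC(C)=O
Why: Pyridine/DMAP-catalysed O-acetylation of the primary allylic alcohol; the carboxylic acid is acylated at the same time to mixed anhydride 29, which water cleaves at the unhindered acetyl carbonyl and so returns the free C19 acid.

Compound list

1 | (R)-carvone, (5R)-2-methyl-5-(prop-1-en-2-yl)cyclohex-2-en-1-one | CC1=CC[C@H](CC1=O)C(=C)C | starting material
2 | lithium dienolate of 1 (enolate towards the α′-carbon) | CC1=CC[C@H](C=C1[O-])C(=C)C.[Li+] | intermediate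
3 | 6-methylcarvone, (5R)-2,6-dimethyl-5-(prop-1-en-2-yl)cyclohex-2-en-1-one, both C6 epimers | CC1=CC[C@H](C(C)C1=O)C(=C)C | intermediate
4 | allyl bromide | C=CCBr | starting material
5 | lithium dienolate of 3 | CC1=CC[C@H](C(C)=C1[O-])C(=C)C.[Li+] | intermediate
6 | 6-allyl-6-methylcarvone, 6-allyl-2,6-dimethyl-5-(prop-1-en-2-yl)cyclohex-2-en-1-one with allyl trans and methyl cis to the isopropenyl group | O=C1C(C)=CC[C@@H](C(=C)C)[C@]1(C)CC=C | intermediate
7 | B-alkyldicyclohexylborane, 6 with the allyl group turned into 3-(dicyclohexylboryl)propyl | O=C1C(C)=CC[C@@H](C(=C)C)[C@]1(C)CCCB(C1CCCCC1)C1CCCCC1 | intermediate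
8 | 6-(3-hydroxypropyl)-2,6-dimethyl-5-(prop-1-en-2-yl)cyclohex-2-en-1-one (configuration of 6) | O=C1C(C)=CC[C@@H](C(=C)C)[C@]1(C)CCCO | intermediate
9 | 5-(3-hydroxyprop-1-en-2-yl)-6-(3-hydroxypropyl)-2,6-dimethylcyclohex-2-en-1-one (configuration of 6) | O=C1C(C)=CC[C@@H](C(=C)CO)[C@]1(C)CCCO | intermediate
10 | 2-[2-(3-hydroxypropyl)-2,4-dimethyl-3-oxocyclohex-4-en-1-yl]prop-2-enal (configuration of 6) | O=C1C(C)=CC[C@@H](C(=C)C=O)[C@]1(C)CCCO | intermediate
11 | 2-[2-(3-hydroxypropyl)-2,4-dimethyl-3-oxocyclohex-4-en-1-yl]prop-2-enoic acid (configuration of 6) | O=C1C(C)=CC[C@@H](C(=C)C(=O)O)[C@]1(C)CCCO | intermediate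
12 | methyl 2-[2-(3-hydroxypropyl)-2,4-dimethyl-3-oxocyclohex-4-en-1-yl]prop-2-enoate (configuration of 6) | O=C1C(C)=CC[C@@H](C(=C)C(=O)OC)[C@]1(C)CCCO | intermediate
13 | methyl 2-[2,4-dimethyl-3-oxo-2-(3-oxopropyl)cyclohex-4-en-1-yl]prop-2-enoate (configuration of 6) | O=C1C(C)=CC[C@@H](C(=C)C(=O)OC)[C@]1(C)CCC=O | intermediate
14 | seco-acid, 3-[6-(3-methoxy-3-oxoprop-1-en-2-yl)-1,3-dimethyl-2-oxocyclohex-3-en-1-yl]propanoic acid, acrylate arm (C5) trans to the propanoic acid arm (C10) | O=C1C(C)=CC[C@@H](C(=C)C(=O)OC)[C@]1(C)CCC(=O)O | intermediate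
15 | acetic acid | CC(=O)O | starting material
16 | methyl 9-oxo-11,12,13,14,15,16-hexanorlabd-7-en-19-oate (trans-decalin, 5α-H, 10β-methyl, 4α-methyl, 4β-ester) | O=C1C(C)=CC[C@H]2[C@@](C)(C(=O)OC)CCC[C@]12C | intermediate
17 | lithium C8=C9 enolate from 16 | [Li+].[O-]C1=C(C)CC[C@H]2[C@@](C)(C(=O)OC)CCC[C@]12C | intermediate
18 | methyl 9-(trifluoromethylsulfonyloxy)-11,12,13,14,15,16-hexanorlabd-8-en-19-oate | O=S(=O)(OC1=C(C)CC[C@H]2[C@@](C)(C(=O)OC)CCC[C@]12C)C(F)(F)F | intermediate
19 | tert-butyl(but-3-yn-1-yloxy)dimethylsilane | C#CCCO[Si](C)(C)C(C)(C)C | starting material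
20 | (E)-[4-(tert-butyldimethylsilyloxy)-2-methylbut-1-en-1-yl]dimethylalane | C[Al](C)/C=C(\C)CCO[Si](C)(C)C(C)(C)C | intermediate
21 | (E)-5-(tert-butyldimethylsilyloxy)-3-methylpent-2-en-1-ol | OC/C=C(\C)CCO[Si](C)(C)C(C)(C)C | intermediate
22 | (E)-1-(tert-butyldiphenylsilyloxy)-5-(tert-butyldimethylsilyloxy)-3-methylpent-2-ene | CC(C)(C)[Si](c1ccccc1)(c1ccccc1)OC/C=C(\C)CCO[Si](C)(C)C(C)(C)C | intermediate
23 | (E)-5-(tert-butyldiphenylsilyloxy)-3-methylpent-3-en-1-ol | CC(C)(C)[Si](c1ccccc1)(c1ccccc1)OC/C=C(\C)CCO | intermediate
24 | (E)-tert-butyl[(5-iodo-3-methylpent-2-en-1-yl)oxy]diphenylsilane | CC(C)(C)[Si](c1ccccc1)(c1ccccc1)OC/C=C(\C)CCI | intermediate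
25 | (E)-[5-(tert-butyldiphenylsilyloxy)-3-methylpent-3-en-1-yl]zinc iodide | CC(C)(C)[Si](c1ccccc1)(c1ccccc1)OC/C=C(\C)CC[Zn]I | intermediate
26 | methyl 15-(tert-butyldiphenylsilyloxy)labda-8,13E-dien-19-oate | CC(C)(C)[Si](c1ccccc1)(c1ccccc1)OC/C=C(\C)CCC1=C(C)CC[C@H]2[C@@](C)(C(=O)OC)CCC[C@]12C | intermediate
27 | lithium 15-(tert-butyldiphenylsilyloxy)labda-8,13E-dien-19-oate | CC(C)(C)[Si](c1ccccc1)(c1ccccc1)OC/C=C(\C)CCC1=C(C)CC[C@H]2[C@@](C)(C(=O)[O-])CCC[C@]12C.[Li+] | intermediate
28 | 15-hydroxylabda-8,13E-dien-19-oic acid | OC/C=C(\C)CCC1=C(C)CC[C@H]2[C@@](C)(C(=O)O)CCC[C@]12C | intermediate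
29 | acetic 15-acetoxylabda-8,13E-dien-19-oic anhydride | CC(=O)OC/C=C(\C)CCC1=C(C)CC[C@H]2[C@@](C)(C(=O)OC(C)=O)CCC[C@]12C | intermediate
30 | 15-acetoxylabda-8,13E-dien-19-oic acid | CC(=O)OC/C=C(\C)CCC1=C(C)CC[C@H]2[C@@](C)(C(=O)O)CCC[C@]12C | target

Total step count: 16.
Longest linear sequence: 12 steps (steps 1–9 and 14–16, from 1); the side chain takes steps 10–13 from 19.

Steps most likely to fail

Step 8. Combination of the tertiary C4 radical with methyl may lose out to disproportionation and to homocoupling, closure onto the enone carbon C7 may compete, and the facial selectivity of the methyl capture may be poor. The fallback uses known chemistry, sets out from 14 and comes back at 26. Acid 14 is esterified with N-hydroxyphthalimide (i-PrN=C=N-i-Pr, DMAP, CH2Cl2) to the N-acyloxyphthalimide F1. Visible-light photoredox reduction (Ru(bpy)3Cl2, Hantzsch ester, i-Pr2NEt, CH2Cl2, blue light) releases the same C2 radical, which closes ring A in a reductive Giese cyclisation and ends as methyl 9-oxo-11,12,13,14,15,16,18-heptanorlabd-7-en-19-oate F2, a mixture of C4 epimers. Conjugate reduction and triflation as in step 9 give methyl 9-(trifluoromethylsulfonyloxy)-11,12,13,14,15,16,18-heptanorlabd-8-en-19-oate F3, and Negishi coupling with 25 as in step 14 gives methyl 15-(tert-butyldiphenylsilyloxy)-18-norlabda-8,13E-dien-19-oate F4. With no ketone left, LiN(i-Pr)2 and MeI (THF, −78 → 0 °C) methylate the C4 ester enolate from the α-face, anti to the C10 methyl, and return 26.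

Step 14. Oxidative addition into the tetrasubstituted enol triflate next to the quaternary C10 may be slower than protonolysis or β-hydride loss of the alkylzinc. The fallback changes the nucleophile to a boron ate complex, sets out from 24 (with 18) and comes back at 26. Iodine–lithium exchange on 24 (t-BuLi, Et2O, −78 °C) and capture with B-methoxy-9-borabicyclo[3.3.1]nonane give lithium B-[(E)-5-(tert-butyldiphenylsilyloxy)-3-methylpent-3-en-1-yl]-B-methoxy-9-boratabicyclo[3.3.1]nonane F5. This is coupled with 18 in a B-alkyl Suzuki–Miyaura reaction (PdCl2(dppf), aq. K3PO4, DMF, 60 °C) to give 26.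

Step 4. The selenium ene reaction may show poor site selectivity (attack at the ring C5–H) or stall at partial conversion. The fallback replaces it by electrophilic chlorination, sets out from 8 and comes back at 9. Ene-type chlorination of the isopropenyl group (Ca(OCl)2, CO2, CH2Cl2/H2O, 0 °C) gives 5-(3-chloroprop-1-en-2-yl)-6-(3-hydroxypropyl)-2,6-dimethylcyclohex-2-en-1-one F6. Displacement with KOAc (NaI cat., DMF, 60 °C) gives 2-[2-(3-hydroxypropyl)-2,4-dimethyl-3-oxocyclohex-4-en-1-yl]prop-2-en-1-yl acetate F7, and methanolysis (K2CO3, MeOH) gives diol 9, which is oxidised with MnO2 as in step 4.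

Further compounds

F1 | step 8 | 1,3-dioxoisoindolin-2-yl 3-[6-(3-methoxy-3-oxoprop-1-en-2-yl)-1,3-dimethyl-2-oxocyclohex-3-en-1-yl]propanoate | O=C1C(C)=CC[C@@H](C(=C)C(=O)OC)[C@]1(C)CCC(=O)ON1C(=O)c2ccccc2C1=O
F2 | step 8 | methyl 9-oxo-11,12,13,14,15,16,18-heptanorlabd-7-en-19-oate (C4 epimers) | O=C1C(C)=CC[C@H]2C(C(=O)OC)CCC[C@]12C
F3 | step 8 | methyl 9-(trifluoromethylsulfonyloxy)-11,12,13,14,15,16,18-heptanorlabd-8-en-19-oate (C4 epimers) | O=S(=O)(OC1=C(C)CC[C@H]2C(C(=O)OC)CCC[C@]12C)C(F)(F)F
F4 | step 8 | methyl 15-(tert-butyldiphenylsilyloxy)-18-norlabda-8,13E-dien-19-oate (C4 epimers) | CC(C)(C)[Si](c1ccccc1)(c1ccccc1)OC/C=C(\C)CCC1=C(C)CC[C@H]2C(C(=O)OC)CCC[C@]12C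
F5 | step 14 | lithium B-[(E)-5-(tert-butyldiphenylsilyloxy)-3-methylpent-3-en-1-yl]-B-methoxy-9-boratabicyclo[3.3.1]nonane | [Li+].CO[B-]1(CC/C(C)=C/CO[Si](c2ccccc2)(c2ccccc2)C(C)(C)C)C2CCCC1CCC2
F6 | step 4 | 5-(3-chloroprop-1-en-2-yl)-6-(3-hydroxypropyl)-2,6-dimethylcyclohex-2-en-1-one (configuration of 6) | O=C1C(C)=CC[C@@H](C(=C)CCl)[C@]1(C)CCCO
F7 | step 4 | 2-[2-(3-hydroxypropyl)-2,4-dimethyl-3-oxocyclohex-4-en-1-yl]prop-2-en-1-yl acetate (configuration of 6) | O=C1C(C)=CC[C@@H](C(=C)COC(C)=O)[C@]1(C)CCCO
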